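The furan-2,4-dione (tetronic acid) ring is cut between the enol carbon C4 and the stereocentre C5. C5 bears the ring oxygen O1 and the future hydroxymethyl carbon C6, so it can be the oxygen-substituted terminus of an allyl palladium cation (C5–C6–C7, O1 already acylated by C2). C4 is a carbonyl carbon and can arrive as a nitronate. Pd2(dba)3·CHCl3 with a chiral bisphosphine thus closes the lactone ring (O1, C2, C3, C4, C5) of an acrolein-derived 3-chloropropenyl 3-nitropropanoate, forming C4–C5 and setting C5 in one operation. Ozonolysis then trims the vinyl group to CH2OH, a Nef reaction turns C4 into the ketone, and C3 is acylated last.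

Key step: step 2

Remark on numbering: ring atoms are O1, C2 (lactone carbonyl), C3, C4 (enol carbon) and C5 (stereocentre). C6 is the hydroxymethyl carbon and C7 is the allyl carbon removed in step 3. The C5 descriptor switches between S and R along the route only because the CIP ranking of C4 and C6 changes; the spatial arrangement stays the same.

Assumption: the (R,R) antipode of the ligand is written as the one expected to give 5S. Its mirror image is used if the sense of induction proves to be the reverse.

Step 1
Reactants: 1 3-nitropropanoic acid; 2 acrolein (prop-2-enal)
Product: 4 3-chloroprop-1-en-1-yl 3-nitropropanoate (E/Z mixture), via 3-nitropropanoyl chloride 3 (not isolated)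
Conditions: (COCl)2, cat. DMF, CH2Cl2, 0 °C to rt; then 2, ZnCl2 (2 mol%), CH2Cl2, −20 °C to rt
Reagents that add atoms: oxalyl chloride, O=C(Cl)C(=O)Cl
Why: Acid chloride formation followed by Lewis-acid-catalysed conjugate (1,4) addition of the acyl chloride to the enal, a known entry to 3-halopropenyl esters, should give the γ-chloro enol ester; the E/Z ratio and any 1-chloroallyl isomer do not matter because all of them ionise to the same allyl cation in step 2.

Step 2
Reactants: 4 3-chloroprop-1-en-1-yl 3-nitropropanoate
Product: 5 (5S)-5-ethenyl-4-nitrooxolan-2-one (both C4 epimers)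
Conditions: Pd2(dba)3·CHCl3 (2.5 mol%), (R,R)-DACH-phenyl ligand [N,N'-(1R,2R)-cyclohexane-1,2-diylbis(2-diphenylphosphinobenzamide)] (7.5 mol%), Cs2CO3 (1.05 equiv), THF (0.01 M), 0 °C to rt
Reagents that add atoms: none
Why: Zerovalent palladium should ionise the allylic chloride to a 1-(acyloxy)allyl palladium cation, carbonate forms the nitronate at C4, and this carbon attacks the oxygen-bearing terminus C5 anti to palladium, forming the C4–C5 bond (Tsuji–Trost asymmetric allylic alkylation). The closest known reactions are the asymmetric alkylations of allylic gem-dicarboxylates and of alkoxyallenes, in which soft carbon nucleophiles attack the oxygen-substituted allyl terminus with high enantioselectivity, and the palladium-catalysed asymmetric allylation of nitroalkanes. The lactone ring (O1, C2, C3, C4, C5) closes in the 5-exo mode with the allyl unit outside the ring, whereas attack at C7 would need a seven-membered enol lactone. C5 is controlled by the chiral ligand: the two diastereomeric allyl complexes that form from achiral 4 should interconvert by π–σ–π exchange through the unsubstituted terminus C7, helped by chloride, so that the configuration is decided by the faster-cyclising complex (Curtin–Hammett control); C4 forms as a mixture and is erased in step 4. The step needs C- over O-alkylation of the nitronate (secured by the soft allyl palladium electrophile), face selectivity at C5 (ligand pocket) and no loss of nitrous acid (one equivalent of a mild heterogeneous base, high dilution).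

Step 3
Reactants: 5 (5S)-5-ethenyl-4-nitrooxolan-2-one
Product: 7 (5R)-5-(hydroxymethyl)-4-nitrooxolan-2-one, via ozonide 6 (not isolated)
Conditions: O3, CH2Cl2, −78 °C; then BH3·SMe2, −78 °C to rt; aq. NH4Cl work-up
Reagents that add atoms: ozone, [O-][O+]=O
Why: Ozonolysis with reductive work-up should cleave only the terminal vinyl group, and borane reduces the ozonide to the primary alcohol without base, so the acidic nitro C–H and C5 (α to the transient aldehyde) are not exposed to eliminating or epimerising conditions.

Step 4
Reactants: 7 (5R)-5-(hydroxymethyl)-4-nitrooxolan-2-one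
Product: 9 (5S)-4-hydroxy-5-(hydroxymethyl)furan-2(5H)-one, via aminofuranone 8 (not isolated)
Conditions: aq. TiCl3 (4.5 equiv, in dilute HCl), DME/H2O, rt; then 60 °C
Reagents that add atoms: water, O
Why: Reductive Nef reaction: trivalent titanium should reduce the secondary nitro group via the oxime to the imine, which rests as the vinylogous carbamate 8 and is hydrolysed in the hot acidic medium to the vinylogous acid 9; the absence of base avoids β-elimination of nitrite or of the C5 acyloxy group, and C5 is not touched.

Step 5
Reactants: 9 (5S)-4-hydroxy-5-(hydroxymethyl)furan-2(5H)-one; 10 13-methyltetradecanoic acid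
Product: 12 (5S)-4-hydroxy-5-(hydroxymethyl)-3-(13-methyltetradecanoyl)furan-2(5H)-one (target), via diester 11 (not isolated)
Conditions: 10 (2.3 equiv), DCC (2.4 equiv), DMAP (1.5 equiv), CH2Cl2/DMF, 0 °C to rt; then K2CO3, MeOH, rt; aq. HCl work-up
Reagents that add atoms: none
Why: Steglich-type O-acylation should give the 4-O-acyl tetronate, which DMAP rearranges to the 3-acyl tricarbonyl (O-to-C acyl migration) while the primary alcohol is esterified as well; carbonate-mediated transesterification then removes only the primary ester, because the tricarbonyl and lactone are protected as the enolate, which also keeps C5 from being deprotonated.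

Compound list
1 | 3-nitropropanoic acid | O=C(O)CC[N+](=O)[O-] | starting material
2 | acrolein (prop-2-enal) | C=CC=O | starting material
3 | 3-nitropropanoyl chloride | O=C(Cl)CC[N+](=O)[O-] | intermediate
4 | 3-chloroprop-1-en-1-yl 3-nitropropanoate (E/Z mixture) | O=C(CC[N+](=O)[O-])OC=CCCl | intermediate
5 | (5S)-5-ethenyl-4-nitrooxolan-2-one (both C4 epimers) | O=C1CC([N+](=O)[O-])[C@H](C=C)O1 | intermediate
6 | 4-nitro-5-(1,2,4-trioxolan-3-yl)oxolan-2-one (ozonide of 5) | O=C1CC([N+](=O)[O-])[C@H](C2OCOO2)O1 | intermediate
7 | (5R)-5-(hydroxymethyl)-4-nitrooxolan-2-one (both C4 epimers) | O=C1CC([N+](=O)[O-])[C@H](CO)O1 | intermediate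
8 | (5R)-4-amino-5-(hydroxymethyl)furan-2(5H)-one | O=C1C=C(N)[C@H](CO)O1 | intermediate
9 | (5S)-4-hydroxy-5-(hydroxymethyl)furan-2(5H)-one | O=C1C=C(O)[C@H](CO)O1 | intermediate
10 | 13-methyltetradecanoic acid | CC(C)CCCCCCCCCCCC(=O)O | starting material
11 | [(2S)-4-hydroxy-3-(13-methyltetradecanoyl)-5-oxo-2,5-dihydrofuran-2-yl]methyl 13-methyltetradecanoate | CC(C)CCCCCCCCCCCC(=O)C1=C(O)[C@H](COC(=O)CCCCCCCCCCCC(C)C)OC1=O | intermediate
12 | (5S)-4-hydroxy-5-(hydroxymethyl)-3-(13-methyltetradecanoyl)furan-2(5H)-one | CC(C)CCCCCCCCCCCC(=O)C1=C(O)[C@H](CO)OC1=O | target

Total step count: 5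
Longest linear sequence: 5 steps (1 → 4 → 5 → 7 → 9 → 12)

Steps most likely to fail

Step 2. Facial selectivity at C5 may be eroded if ring closure outruns the interconversion of the allyl complexes, if uncatalysed closure competes, or if the allylic lactone product is ionised again by the catalyst; nitrous acid may also be lost from the nitro ester. The fallback generates the allyl cation from a prochiral gem-diester, so that the enantio-determining event becomes ionisation of one of two enantiotopic carboxylates, as established for allylic gem-dicarboxylates. Setting out from 1, DCC (0.5 equiv) in CH2Cl2 should give 3-nitropropanoic anhydride F1 after removal of the urea. FeCl3-catalysed addition of F1 to acrolein 2 should give prop-2-ene-1,1-diyl bis(3-nitropropanoate) F2 as the prochiral gem-diester. With Pd2(dba)3·CHCl3, the same ligand and Cs2CO3, one carboxylate of F2 is ionised, and the nitronate of the remaining ester closes the lactone through the same C4–C5 bond, returning to the route at 5.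

Step 4. The reduction may stall at the amine (vinylogous carbamate) stage, or the very polar acid may not separate from the titanium salts. The fallback removes the nitro group oxidatively. Setting out from 7, NaOMe (1.0 equiv) in MeOH at 0 °C should give sodium [(2R)-2-(hydroxymethyl)-5-oxooxolan-3-ylidene]azinate F3 as the nitronate salt of 7. Ozone at −78 °C should then cleave the C=N bond of F3 in an oxidative Nef reaction, returning to the route at 9. Ozone is dosed only to the end point, and nitrite is removed by ion exchange before acidification so that C3 is not nitrosated.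

Step 5. The O-to-C acyl shift may be incomplete in the presence of the second ester, or the cleavage may not discriminate cleanly between the primary ester and the ring. The fallback masks the alcohol first. Setting out from 9, trityl chloride in pyridine should give (5S)-4-hydroxy-5-[(trityloxy)methyl]furan-2(5H)-one F4 with the primary alcohol masked. Acid 10 (1.2 equiv), DCC and DMAP should then convert F4 into (5S)-4-hydroxy-3-(13-methyltetradecanoyl)-5-[(trityloxy)methyl]furan-2(5H)-one F5 by the same O-acylation and acyl shift. In 80% aqueous acetic acid at 50 °C, F5 should lose the trityl group, returning to the route at 12.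

Further compounds
F1 | step 2 | 3-nitropropanoic anhydride | O=C(CC[N+](=O)[O-])OC(=O)CC[N+](=O)[O-]
F2 | step 2 | prop-2-ene-1,1-diyl bis(3-nitropropanoate) | C=CC(OC(=O)CC[N+](=O)[O-])OC(=O)CC[N+](=O)[O-]
F3 | step 4 | sodium [(2R)-2-(hydroxymethyl)-5-oxooxolan-3-ylidene]azinate | O=C1CC(=[N+]([O-])[O-])[C@H](CO)O1.[Na+]
F4 | step 5 | (5S)-4-hydroxy-5-[(trityloxy)methyl]furan-2(5H)-one | O=C1C=C(O)[C@H](COC(c2ccccc2)(c2ccccc2)c2ccccc2)O1
F5 | step 5 | (5S)-4-hydroxy-3-(13-methyltetradecanoyl)-5-[(trityloxy)methyl]furan-2(5H)-one | CC(C)CCCCCCCCCCCC(=O)C1=C(O)[C@H](COC(c2ccccc2)(c2ccccc2)c2ccccc2)OC1=O
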